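**Plan**
- Atom labels: C1 (CH–O-senecioyl), C2 (CH2), C3 (CH–O-isovaleryl), C4 (CMe2), C5 and C6 (cyclobutane CH), C7 (C=O), C8 (=CH), C9 (=CMe), C10 (cyclobutane CH), C11 (quaternary CMe). Ring A = C6–C7–C8–C9–C10–C11; ring B = C1–C2–C3–C4–C5–C6–C11.
- Cuts, in retrosynthetic order: the C1 ester; the C7 carbonyl (back to an allylic CH2); C5–H (back to C5–OH); the cyclobutane bond C5–C10; C6–C7 and C10–C11 together (isoprene cycloaddition); the C1 and C5 carbonyls of ring B (back to allylic CH2 groups).
- Enabling feature: with C5–C10 cut, rings A and B form a cis-fused cyclohexene–cycloheptanone. In it C5 and C10 stand 1,4 across the C6–C11 fusion bond, so the C10 hydrogen, allylic to C8=C9, is the γ-hydrogen of the C5 ketone.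
- Forward order: ring B first (Claisen ring expansion of a linalool-derived vinyloxolane), ring A second (Diels–Alder on the ring-B ene-dione), the cyclobutane last (light). C5 deoxygenation, C7 oxidation and the C1 ester follow.
- Stereochemistry: C3 and C1 come from two oxazaborolidine-catalysed ketone reductions. C6/C11 come from suprafacial cycloaddition on the ring-B face selected by C3. C5/C10 are enforced by the cis fusion and the C1–C4 tether.

Key step: step 9

Remark: in these labels the target is (1R,3R,5S,6R,10R,11R). Racemic linalool suffices because its stereocentre is lost in step 2.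

**Step 1**
Reactants: 1 (±)-linalool
Product: 2 bromo ether 5-(2-bromopropan-2-yl)-2-ethenyl-2-methyloxolane
Conditions: NBS, CH2Cl2, 0 °C to rt
Reagents that add atoms: N-bromosuccinimide, O=C1CCC(=O)N1Br
Why: Bromoetherification, in which the bromonium ion of the electron-rich trisubstituted alkene is opened 5-exo by the tertiary hydroxyl while the vinyl group stays untouched; the stereocentres formed are erased in step 2.

**Step 2**
Reactants: 2 bromo ether
Product: 4 karahanaenone (2,2,5-trimethylcyclohept-4-en-1-one), via allyl vinyl ether 3 (not isolated)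
Conditions: 2,4,6-collidine, reflux (about 170 °C)
Reagents that add atoms: none
Why: E2 loss of HBr toward the ring C–H gives the tetrasubstituted enol ether 3, which at the same temperature undergoes Claisen rearrangement with two-carbon ring expansion, a known entry to cyclohept-4-enones that places CMe2 (C4) beside the carbonyl (C3) and the methyl on C11 without regiochemical ambiguity.

**Step 3**
Reactants: 4 karahanaenone
Product: 5 (1R)-2,2,5-trimethylcyclohept-4-en-1-ol
Conditions: (S)-2-methyl-CBS-oxazaborolidine (10 mol %), catecholborane, toluene, −78 to −40 °C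
Reagents that add atoms: none
Why: Corey–Bakshi–Shibata reduction; the ketone is flanked by a quaternary carbon and a methylene, the size contrast this catalyst reads best, so the (S)-catalyst should give (R)-C3, and catecholborane leaves the alkene alone.

**Step 4**
Reactants: 5 (1R)-alcohol; 6 3-methylbutanoyl chloride
Product: 7 (1R)-2,2,5-trimethylcyclohept-4-en-1-yl 3-methylbutanoate
Conditions: pyridine, DMAP (cat.), CH2Cl2, 0 °C to rt
Reagents that add atoms: 3-methylbutanoyl chloride (6), CC(C)CC(=O)Cl
Why: DMAP-catalysed acylation of a secondary alcohol, which installs the final C3 ester early and does not touch the stereocentre.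

**Step 5**
Reactants: 7 cycloheptenyl isovalerate
Product: 9 ring-B ene-dione (1R)-2,2,5-trimethyl-3,6-dioxocyclohept-4-en-1-yl 3-methylbutanoate, via enone 8 (not isolated)
Conditions: Rh2(cap)4 (dirhodium tetrakis(caprolactamate), 1 mol %), 70% aq. t-BuOOH (excess, in portions), 1,2-dichloroethane, 40 °C
Reagents that add atoms: tert-butyl hydroperoxide, CC(C)(C)OO
Why: Radical allylic oxidation by tert-butylperoxyl radicals, a catalyst system known to take cycloalkenes to enones and enones on to ene-1,4-diones; both methylenes flanking C6=C11 end as carbonyls whichever reacts first, methylene C–H is preferred over methyl C–H, and the absence of base spares the β-acyloxy ketone from elimination.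

**Step 6**
Reactants: 9 ring-B ene-dione; 10 isoprene
Product: 11 cis-fused adduct (3R,6S,11R)-C1,C5-dione
Conditions: isoprene (excess), BF3·OEt2 (30 mol %), CH2Cl2, −78 to −30 °C
Reagents that add atoms: isoprene (10), C=CC(C)=C
Why: Lewis acid-catalysed Diels–Alder reaction; BF3 should bind the more basic C5 carbonyl (fed vinylogously by the C11 methyl, with a free lone pair beside C6–H) and so make C11 the electrophilic terminus that takes the CH2 next to the methyl-bearing carbon of isoprene, suprafacial addition makes H6 and the C11 methyl cis, and the diene should take the convex face of the chair-like ring-B conformer whose C3 acyloxy group is pseudoaxial (no syn-axial hydrogens, since C1 and C5 are trigonal) and whose pseudoaxial C4 methyl screens the other face, which puts ring A on the side of the C3 oxygen.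

**Step 7**
Reactants: 11 cis-fused dione
Product: 12 (1R,3R,6S,11R)-C1 alcohol
Conditions: (S)-2-methyl-CBS-oxazaborolidine (20 mol %), catecholborane, toluene–CH2Cl2, −78 to −20 °C; MeOH, pH 7 buffer
Reagents that add atoms: none
Why: Corey–Bakshi–Shibata reduction under catalyst control; only the C1 ketone (quaternary C11 against CH2) can engage the catalyst because the C5 ketone is buried between C4 and C6, and the (S)-catalyst should deliver hydride from the ring-A side to give (R)-C1 with its oxygen trans to the C3 oxygen.

**Step 8**
Reactants: 12 C1 alcohol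
Product: 13 silyl ether ketone (1R,3R,6S,11R), the photochemical precursor
Conditions: TBSOTf, 2,6-lutidine, CH2Cl2, 0 °C
Reagents that add atoms: tert-butyldimethylsilyl triflate, CC(C)(C)[Si](C)(C)OS(=O)(=O)C(F)(F)F
Why: Silyl triflate silylation, the standard for hindered secondary alcohols; it blocks lactol formation with the C5 ketone, and its bulk keeps C1 equatorial on ring A, which favours the conformer needed in step 9.

**Step 9**
Reactants: 13 silyl ether ketone
Product: 15 tricyclic C5 cyclobutanol (1R,3R,5S,6S,10R,11S), via hydroxy 1,4-diradical 14 (not isolated)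
Conditions: hν (300 nm, Pyrex), degassed MeCN (about 5 mM), −20 °C
Reagents that add atoms: none
Why: n,π* excitation of the C5 ketone is followed by 1,5-hydrogen transfer from the pseudoaxial allylic C10–H through a six-membered, boat-like transition state, and the hydroxy 1,4-diradical 14 collapses by C5–C10 coupling. This is the Norrish–Yang photocyclisation of a ketone bearing a γ-hydrogen, closest in kind to the closure of axial acylcyclohexanes to bicyclo[3.1.1]heptan-6-ols. The one new ring, the cyclobutane C5–C6–C11–C10, closes by transannular recombination of the 1,4-diradical across the C6–C11 fusion bond, which turns rings A and B into the doubly bridged tricycle with a single bond. C10 is set by the cis fusion, since C5 can reach ring A only on the face on which it is attached at C6, and C5 is set by the C1–C4 tether, which can span the cyclobutane only on the side away from the C7–C9 bridge and so leaves the hydroxyl over that bridge. The step needs abstraction at C10–H rather than at C11–CH3, C1–H or C2–H and closure at C10 rather than at C8 of the allyl radical: C10–H is the weakest bond and is syn-axial to C5 in the ring-A conformer that keeps the silyloxy-bearing C1 equatorial, the methyl is then anti to C5, the C1 and C2 hydrogens lie inside ring B behind an outward-pointing carbonyl oxygen, and the ring-B torsion that allows abstraction leaves the C5 p-orbital aimed at C10, not C8. α-Cleavage toward quaternary C4 is the main competitor, but it gives a tethered acyl/tert-alkyl diradical that should mostly reclose, harmlessly because C4 is not stereogenic, and low temperature together with a hydrogen-bond-accepting solvent favours abstraction and holds back reverse hydrogen transfer.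

**Step 10**
Reactants: 15 cyclobutanol
Product: 16 C5 methyl oxalate
Conditions: methyl chlorooxoacetate, DMAP, CH2Cl2, 0 °C to rt
Reagents that add atoms: methyl chlorooxoacetate, COC(=O)C(=O)Cl
Why: DMAP-mediated acylation with a small, very electrophilic acid chloride reaches the hindered tertiary alcohol without generating the alkoxide, which in a 2-vinylcyclobutanol would invite ring opening or rearrangement.

**Step 11**
Reactants: 16 methyl oxalate
Product: 17 deoxygenated tricycle (C5–H)
Conditions: Bu3SnH, AIBN (cat.), toluene, 110 °C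
Reagents that add atoms: none
Why: Barton–McCombie-type radical deoxygenation of a tertiary alkyl methyl oxalate; stannyl radical addition and C–O scission give the C5 cyclobutyl radical, whose ring opening is slow, and hydrogen can arrive only on the face toward the C7–C9 bridge because the C1–C4 tether holds C4 on the other, so C5 takes the configuration of the target.

**Step 12**
Reactants: 17 deoxygenated tricycle
Product: 18 C7 enone silyl ether
Conditions: CrO3, 3,5-dimethylpyrazole, CH2Cl2, −20 °C
Reagents that add atoms: chromium trioxide, O=[Cr](=O)=O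
Why: Allylic oxidation with the chromium trioxide–dimethylpyrazole complex, the α-pinene-to-verbenone type of conversion; C7 is the only allylic methylene, the bridgehead C10–H cannot give a planar allyl system, and the C9 methyl reacts more slowly.

**Step 13**
Reactants: 18 enone silyl ether
Product: 19 C1 hydroxy enone
Conditions: HF·pyridine, THF, 0 °C to rt
Reagents that add atoms: none
Why: Fluoride-driven Si–O cleavage in an acidic medium leaves the enone and the C3 ester intact and avoids base-induced acyl migration.

**Step 14**
Reactants: 19 hydroxy enone; 20 3-methylbut-2-enoyl chloride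
Product: 21 target CNP0335239.1
Conditions: pyridine, DMAP (cat.), CH2Cl2, 0 to 40 °C
Reagents that add atoms: 3-methylbut-2-enoyl chloride (20), CC(C)=CC(=O)Cl
Why: DMAP-catalysed acylation with retention at C1; pyridine in place of a trialkylamine limits vinylketene formation and hence deconjugation of the senecioyl group.

**Compound list**
1 | (±)-linalool (3,7-dimethylocta-1,6-dien-3-ol) | CC(C)=CCCC(C)(O)C=C | starting material
2 | 5-(2-bromopropan-2-yl)-2-ethenyl-2-methyloxolane (racemic, both diastereomers) | CC1(C=C)CCC(O1)C(C)(C)Br | intermediate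
3 | 2-ethenyl-2-methyl-5-(propan-2-ylidene)oxolane (racemic, not isolated) | CC(C)=C1CCC(C)(C=C)O1 | intermediate
4 | karahanaenone, 2,2,5-trimethylcyclohept-4-en-1-one | CC1=CCC(C)(C)C(=O)CC1 | intermediate
5 | (1R)-2,2,5-trimethylcyclohept-4-en-1-ol (carbinol carbon = C3) | CC1=CCC(C)(C)[C@H](O)CC1 | intermediate
6 | 3-methylbutanoyl chloride | CC(C)CC(=O)Cl | starting material
7 | (1R)-2,2,5-trimethylcyclohept-4-en-1-yl 3-methylbutanoate | CC1=CCC(C)(C)[C@H](OC(=O)CC(C)C)CC1 | intermediate
8 | (1R)-2,2,5-trimethyl-3-oxocyclohept-4-en-1-yl 3-methylbutanoate (C5 ketone, not isolated) | CC1=CC(=O)C(C)(C)[C@H](OC(=O)CC(C)C)CC1 | intermediate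
9 | (1R)-2,2,5-trimethyl-3,6-dioxocyclohept-4-en-1-yl 3-methylbutanoate (C1,C5 ene-dione) | CC1=CC(=O)C(C)(C)[C@H](OC(=O)CC(C)C)CC1=O | intermediate
10 | isoprene (2-methylbuta-1,3-diene) | C=CC(C)=C | starting material
11 | (1R,4R,7S)-1,5,5,10-tetramethyl-2,6-dioxobicyclo[5.4.0]undec-9-en-4-yl 3-methylbutanoate (cis-fused; route labels 3R,6S,11R) | O=C1C[C@@H](OC(=O)CC(C)C)C(C)(C)C(=O)[C@H]2CC=C(C)C[C@]21C | intermediate
12 | 2-hydroxy-1,5,5,10-tetramethyl-6-oxobicyclo[5.4.0]undec-9-en-4-yl 3-methylbutanoate (cis-fused; route labels 1R,3R,6S,11R; C1–OH trans to C3–O and anti to ring A) | O[C@@H]1C[C@@H](OC(=O)CC(C)C)C(C)(C)C(=O)[C@H]2CC=C(C)C[C@]21C | intermediate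
13 | 2-(tert-butyldimethylsilyloxy)-1,5,5,10-tetramethyl-6-oxobicyclo[5.4.0]undec-9-en-4-yl 3-methylbutanoate (route labels 1R,3R,6S,11R) | CC(C)(C)[Si](C)(C)O[C@@H]1C[C@@H](OC(=O)CC(C)C)C(C)(C)C(=O)[C@H]2CC=C(C)C[C@]21C | intermediate
14 | C5-hydroxy C5/C10 1,4-diradical of 13 (not isolated) | CC(C)(C)[Si](C)(C)O[C@@H]1C[C@@H](OC(=O)CC(C)C)C(C)(C)[C](O)[C@H]2CC=C(C)[CH][C@]21C | intermediate
15 | 3-(tert-butyldimethylsilyloxy)-7-hydroxy-2,6,6,9-tetramethyltricyclo[5.4.0.0^2,8]undec-9-en-5-yl 3-methylbutanoate (route labels 1R,3R,5S,6S,10R,11S; OH over the C7–C9 bridge) | CC(C)(C)[Si](C)(C)O[C@@H]1C[C@@H](OC(=O)CC(C)C)C(C)(C)[C@]2(O)[C@H]3CC=C(C)[C@@H]2[C@]31C | intermediate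
16 | C5 methyl oxalate of 15 | CC(C)(C)[Si](C)(C)O[C@@H]1C[C@@H](OC(=O)CC(C)C)C(C)(C)[C@]2(OC(=O)C(=O)OC)[C@H]3CC=C(C)[C@@H]2[C@]31C | intermediate
17 | 3-(tert-butyldimethylsilyloxy)-2,6,6,9-tetramethyltricyclo[5.4.0.0^2,8]undec-9-en-5-yl 3-methylbutanoate (route labels 1R,3R,5R,6R,10R,11S) | CC(C)(C)[Si](C)(C)O[C@@H]1C[C@@H](OC(=O)CC(C)C)C(C)(C)[C@@H]2[C@H]3CC=C(C)[C@@H]2[C@]31C | intermediate
18 | 3-(tert-butyldimethylsilyloxy)-2,6,6,9-tetramethyl-11-oxotricyclo[5.4.0.0^2,8]undec-9-en-5-yl 3-methylbutanoate (route labels 1R,3R,5S,6R,10R,11R) | CC(C)(C)[Si](C)(C)O[C@@H]1C[C@@H](OC(=O)CC(C)C)C(C)(C)[C@@H]2[C@H]3C(=O)C=C(C)[C@@H]2[C@]31C | intermediate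
19 | 3-hydroxy-2,6,6,9-tetramethyl-11-oxotricyclo[5.4.0.0^2,8]undec-9-en-5-yl 3-methylbutanoate (route labels 1R,3R,5S,6R,10R,11R) | O[C@@H]1C[C@@H](OC(=O)CC(C)C)C(C)(C)[C@@H]2[C@H]3C(=O)C=C(C)[C@@H]2[C@]31C | intermediate
20 | 3-methylbut-2-enoyl chloride (senecioyl chloride) | CC(C)=CC(=O)Cl | starting material
21 | CNP0335239.1, 2,6,6,9-tetramethyl-5-(3-methylbutanoyloxy)-11-oxotricyclo[5.4.0.0^2,8]undec-9-en-3-yl 3-methylbut-2-enoate (route labels 1R,3R,5S,6R,10R,11R) | CC(C)=CC(=O)O[C@@H]1C[C@@H](OC(=O)CC(C)C)C(C)(C)[C@@H]2[C@H]3C(=O)C=C(C)[C@@H]2[C@]31C | target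

**Total step count:** 14. **Longest linear sequence:** 14 steps, from linalool.

**Steps most likely to fail**

**Step 9.**
- What may go wrong:
  - The α-cleavage diradical may escape by disproportionation instead of reclosing.
  - The hydroxy diradical may return its hydrogen, break the C6–C11 bond, or couple at the far end of the allyl radical.
  - The ring-A alkene may deactivate the excited ketone.
- The fallback changes the substrate and the order of the endgame. It sets out from alcohol 12 and comes back at target 21.
- Rationale:
  - An acyloxy group at C1 removes the activated α-oxy C–H.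
  - The enoate can drain the ketone triplet, the main source of α-cleavage, so that the singlet abstraction channel remains.
- Sequence:
  - Acylation of 12 with 20 (pyridine, DMAP) would give the C1 senecioate ketone F1.
  - Irradiation of F1 as in step 9 would give the diester cyclobutanol F2.
  - Methyl chlorooxoacetate and DMAP would give the diester oxalate F3.
  - Bu3SnH and AIBN would give the deoxygenated diester F4.
  - Chromium trioxide–dimethylpyrazole oxidation of C7 then gives 21 directly.
- The variant is held in reserve because the enoate must survive irradiation, tin hydride and hexavalent chromium.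

**Step 6.**
- What may go wrong:
  - The orientation may be taken over by the C1 carbonyl.
  - The two faces of ring B may be poorly differentiated.
  - The Lewis acid may trigger loss of the β-acyloxy group.
- The fallback replaces the cycloaddition by a stepwise annulation steered by a C1 stereocentre set first. It sets out from ene-dione 9 and comes back at silyl ether ketone 13.
- Sequence:
  - Catalyst-controlled reduction of the less hindered C1 carbonyl ((S)-2-methyl-CBS-oxazaborolidine, catecholborane) would give the γ-hydroxy enone F5.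
  - TBSOTf and 2,6-lutidine would give its silyl ether F6.
  - Methallylcopper (methallylmagnesium chloride, CuBr·SMe2, Me3SiCl, THF, −78 °C) should add to C11 anti to the neighbouring C1 silyloxy group and give the trimethylsilyl enol ether F7.
  - Tsuji-type allylation of F7 (diallyl carbonate, Pd2(dba)3, PPh3, Bu4N[Ph3SiF2]) should bring the allyl group to C6 anti to the pseudoaxial C11 methyl and give the allyl methallyl ketone F8.
  - Ring-closing metathesis with the second-generation Grubbs catalyst (CH2Cl2, 40 °C) closes C8=C9 and delivers 13.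

**Step 10.**
- What may go wrong:
  - Acylation of the tertiary hydroxyl, wedged between C4 and the C7–C9 bridge, may stall.
  - The strained homoallylic alcohol may open under forcing conditions.
- The fallback activates the oxygen through trivalent phosphorus instead of an acyl group. It sets out from cyclobutanol 15 and comes back at 17.
- Sequence:
  - 2-(2-Iodophenyl)ethyl methyl N,N-diisopropylphosphoramidite and 1H-tetrazole would give the mixed phosphite F9.
  - With Bu3SnH and AIBN in refluxing benzene, the aryl radical attacks phosphorus. β-Scission of the phosphoranyl radical releases the same C5 radical, which is reduced to 17.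

**Further compounds**
F1 | step 9 | C1 senecioate of ketone 12 (cis-fused bicyclic diester ketone) | CC(C)=CC(=O)O[C@@H]1C[C@@H](OC(=O)CC(C)C)C(C)(C)C(=O)[C@H]2CC=C(C)C[C@]21C
F2 | step 9 | tricyclic C5 cyclobutanol diester | CC(C)=CC(=O)O[C@@H]1C[C@@H](OC(=O)CC(C)C)C(C)(C)[C@]2(O)[C@H]3CC=C(C)[C@@H]2[C@]31C
F3 | step 9 | C5 methyl oxalate of F2 | CC(C)=CC(=O)O[C@@H]1C[C@@H](OC(=O)CC(C)C)C(C)(C)[C@]2(OC(=O)C(=O)OC)[C@H]3CC=C(C)[C@@H]2[C@]31C
F4 | step 9 | deoxygenated tricyclic diester (C7 still CH2) | CC(C)=CC(=O)O[C@@H]1C[C@@H](OC(=O)CC(C)C)C(C)(C)[C@@H]2[C@H]3CC=C(C)[C@@H]2[C@]31C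
F5 | step 6 | (C1R,C3R) γ-hydroxy enone of ring B | O[C@@H]1C[C@@H](OC(=O)CC(C)C)C(C)(C)C(=O)C=C1C
F6 | step 6 | tert-butyldimethylsilyl ether of F5 | CC(C)(C)[Si](C)(C)O[C@@H]1C[C@@H](OC(=O)CC(C)C)C(C)(C)C(=O)C=C1C
F7 | step 6 | C5 trimethylsilyl enol ether carrying methyl and methallyl on C11 | CC(C)(C)[Si](C)(C)O[C@@H]1C[C@@H](OC(=O)CC(C)C)C(C)(C)C(O[Si](C)(C)C)=C[C@@]1(C)CC(C)=C
F8 | step 6 | C6-allyl C11-methallyl cycloheptanone (allyl cis to methallyl) | CC(C)(C)[Si](C)(C)O[C@@H]1C[C@@H](OC(=O)CC(C)C)C(C)(C)C(=O)[C@@H](CC=C)[C@@]1(C)CC(C)=C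
F9 | step 10 | C5 2-(2-iodophenyl)ethyl methyl phosphite of 15 | CC(C)(C)[Si](C)(C)O[C@@H]1C[C@@H](OC(=O)CC(C)C)C(C)(C)[C@]2(OP(OC)OCCc4ccccc4I)[C@H]3CC=C(C)[C@@H]2[C@]31C
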